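# Chemoenzymatic route to CNP0274187.1 (26) through (+)-germacrene A

**Compound numbers used throughout:** 1 farnesol; 2 farnesyl bromide; 3 farnesyl diphosphate; 4 (+)-germacrene A; 5 and 6 the 12-alcohol and 12-aldehyde on the way to germacrene A acid 7; 8 8β-hydroxy acid; 9 6α,8β-dihydroxy acid; 10 eupatolide; 11 angelic acid; 12 mixed anhydride; 13 eupatolide angelate; 14 1β,10α-epoxide; 15 and 16 5β-hydroperoxide and 5β-alcohol; 17 5α-formate; 18 5α-alcohol; 19 bridged ether 1β-ol; 20 borane adduct; 21 1β,15-diol; 22 15-silyl ether; 23 1-ketone; 24 enol silane; 25 enone silyl ether; 26 target.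

## Analysis of the target

In germacrane numbering, 26 is a ten-membered carbocycle C1–C10 that carries C14 on C10, C15 on C4 and the three-carbon unit C11–C13 on C7. An ether oxygen between C5 and C10 divides it into ring A, an oxepenone (O, C10, C1 ketone, C2=C3, C4, C5), and ring B, an oxepane (O, C5, C6, C7, C8, C9, C10). An α-methylene-γ-lactone (C6–O–C12, C11=C13) is trans-fused at C6–C7, C8 carries an angelate and C4 a hydroxymethyl group.

There are six stereocentres. C6 (O α), C7 (C11 β) and C8 (O β) are arranged as in the 8β-oxygenated germacrolides. The ether oxygen is α at C5 but β at C10, so ring B leaves ring A from opposite faces at the two bridgeheads. This is a trans (in/out) bridge, with the oxygen sitting where the C5–C10 bond of a trans-fused eudesmane would be. The C4 hydroxymethyl group is β, cis to C6 on ring A.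

The sensitive groups are the methylene lactone (a Michael acceptor towards bases, amines, thiols and hydrides), the angelate (Z to E isomerization) and the C5–O bond. That bond lies δ to the C1 carbonyl across C2=C3, so deprotonation at C4 would open the bridge by E1cB elimination.

The difficulty is a strained trans bridge in a medium ring, a quaternary C10, oxidation at seven of the ten ring carbons, and no tolerance for strong base or nucleophiles once the oxidation pattern is complete.

The strategy rests on one feature: the carbocycle with C14, C15 and C11–C13 is a head-to-tail folded farnesyl chain whose closing bond is C6–C7. C7 has the configuration of (+)-germacrene A, and the oxygens at C12, C6 and C8 are where plant cytochrome P450 enzymes place them.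

## Retrosynthetic reasoning

**26 to 23 (C2=C3 and the silyl group).** The C2=C3 double bond is removed first, together with a silyl group on the C15 oxygen, which leads to ketone 23. The alkene goes in last because, once it is conjugated, the C5 ether oxygen becomes a vinylogous β-leaving group. The forward dehydrogenation must therefore work without strong base. C2 is the only enolizable position, since C10 is quaternary.

**23 to 19 (C1 carbonyl, C15–O and C4–H).** The C1 ketone is traced to a 1β-alcohol (22, 21). The C15–O and C4–H bonds are then cut together, back to the exocyclic C4=C15 alkene of 19. Hydroboration is chosen over allylic oxidation of a C15 methyl group because oxidation would have to beat the C14 methyl on the more electron-rich alkene. Addition to the alkene of the rigid bicycle also sets C4: the reagent must come from the face away from C6, which leaves the hydroxymethyl group β.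

**19 to 18 (the C10–O bond of the bridge).** This cut opens both seven-membered rings at once and gives the 5α-hydroxy 1β,10α-epoxide 18. The cut is made at C10 and not at C5 for three reasons. C10 is the tertiary carbon of an epoxide that forms on the exposed face of the 1(10)-alkene. Opening it from inside the ring inverts C10 and puts oxygen on the β face, whereas direct oxidation of the alkene to a ketol would deliver oxygen to the wrong (α) face. The epoxide oxygen left on C1 is the one needed for the ketone. The forward step must be a stereospecific displacement, because the trans bridge is presumably the less stable arrangement.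

**18 to 14 (the C5–O bond).** The C5 oxygen is traced to the 4,5-alkene of 14 through an ene oxygenation. This places oxygen on C5 and moves the double bond to C4=C15, which is what the later hydroboration needs. Attack from outside the ring gives the 5β configuration (16), so one inversion (17, then 18) is included to reach the 5α-alcohol.

**14 to 13 (epoxide).** The epoxide goes back to the 1(10)-alkene of 13. This alkene is the most electron-rich in the molecule, so it reacts first and is masked before the 4,5-alkene is touched.

**13 to 10 and 11 (ester C–O bond).** The angelate is cut early. In the forward direction the ester is made before any oxidation, so that it protects the 8β-hydroxyl of 10, which could otherwise take part in transannular reactions.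

**10 to 4 (oxygens at C6, C8 and C12).** The lactone C6–O bond, the C8–O bond and the oxidation of C12 are traced through 8 and 7 to hydrocarbon 4. These are C–H oxidations at positions that no chemical reagent can tell apart on a germacrene, so three P450 enzymes are used. Hydroxylation at C8 comes before lactone formation because the 8β-hydroxylase accepts the open acid 7 and not the lactone.

**4 to 3 (C6–C7, the key disconnection).** Cutting C6–C7 opens the carbocycle to the linear diphosphate 3. This is the only ring-forming C–C bond of the synthesis. The cut is placed here because the cyclization gives the whole ten-membered ring, both (E)-alkenes, all three appendages and C7 in one step.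

**3 to 1.** The diphosphate ester is traced through bromide 2 to commercial alcohol 1 by two standard steps, so the risk of the early part of the route sits in the cyclization.

## Alternatives that were turned down

**Alternative 1:** The disconnection is the C8=C9 double bond of the tricyclic enol silane A1 (ring-closing metathesis).
- Forward step: a ruthenium alkylidene of the second-generation Hoveyda–Grubbs type would join the vinyl group on C10 to the silyl enol ether carbon C8. This closes ring B across a ring A that is already complete. Hydrolysis, reduction at C8 and acylation would follow.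
- For: the stereocentres of ring A and of the lactone would be set one by one with reagent control before the second ring is closed. The trans relation at C5 and C10 is then certain, which is stronger than in the chosen route, where it depends on one transannular step. Metathesis to cyclic enol ethers is established.
- Against: the ring closure joins a vinyl group on a quaternary carbon to a geminally disubstituted, electron-rich enol ether, both slow partners. It has to do so while building a strained trans-bridged ring, and with an enone and a methylene lactone present that can occupy the catalyst. C8 must then be set by reducing a ketone next to C7. The open-chain material needs a long protected sequence.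
- Comparison: the chosen strategy gives up the certainty at the bridge and gains the whole carbocycle and three stereocentres (C6, C7, C8) from four enzymatic steps without protecting groups.

**Alternative 2:** The disconnection is C3–C4 of the ten-membered ring with reconnection of C1 to C6 (anionic oxy-Cope ring expansion), leading to cyclodecenone A2.
- Forward step: a potassium alkoxide at C1 drives a [3,3] shift that expands a six-membered ring by four carbons and gives A2.
- For: the rearrangement is dependable and fast. The chirality comes from carvone. The C1 carbonyl and the tertiary C10 oxygen arrive with their configuration already fixed, which is a real advantage over the chosen route, where C10 must be set by epoxide opening.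
- Against: in A2, C5 and C6 are still alkene carbons and C11–C13 is an unoxidized isopropenyl group. The ether oxygen at C5, the lactone oxygen at C6, the C12 carboxyl and the C2=C3 alkene all remain to be made chemically, face-selectively on a flexible ring and under several protecting groups. C4 depends on the chair or boat course of the shift and on alkene geometry.
- Comparison: the chosen strategy offers the oxidations at C12, C6 and C8 with complete regio- and stereocontrol instead.

**Alternative 3:** The disconnection is C7–C8 within ring B (indium Barbier annulation), leading to oxepane A3.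
- Forward step: indium metal would convert an allylic bromide into an allylindium that adds through C7 to a C8 aldehyde. This closes the oxepane and gives A3.
- For: one mild, water-tolerant step would form a C–C bond, ring B, the C7 and C8 stereocentres and the methylene ester of the lactone. It needs no specialized enzymes, which is a point in its favour over the chosen route, where C8 and C6 depend on two P450 enzymes.
- Against: a seven-membered ring must close with the right C7/C8 relation through a transition state that is not easy to predict. C4, C5, C6, C10 and the C1 carbinol must all be built beforehand in a long acyclic sequence with three kinds of protecting group. Ring A still has to be closed, oxidized at C1 and lactonized afterwards.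
- Comparison: the chosen strategy is much shorter to the ring system and carries no protecting group until its last four steps.

Key step: step 3

Remark on the chemistry: germacrane numbering and α/β descriptors are used for all compounds. 3 is handled as its ammonium salt and drawn as the free acid. The bridge is taken as the target structure encodes it, with oxygen α at C5 and β at C10. Attack from outside the ring on the 4,5-alkene is assumed to give the 5β-oxygenated product.

## Steps

Step 1
Reactants: 1 (2E,6E)-farnesol
Product: 2 (2E,6E)-farnesyl bromide
Conditions: PBr3 (0.4 equiv), Et2O, −10 °C; used crude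
Reagents that add atoms: phosphorus tribromide, BrP(Br)Br
Why: Bromination of the primary allylic alcohol through its bromophosphite, with SN2 attack of bromide. At low temperature the (2E,6E) geometry should be kept and allylic transposition should stay minor.

Step 2
Reactants: 2 (2E,6E)-farnesyl bromide
Product: 3 (2E,6E)-farnesyl diphosphate
Conditions: (n-Bu4N)3HP2O7, MeCN, rt; then cation-exchange resin (NH4+ form), NH4HCO3 buffer, cellulose chromatography
Reagents that add atoms: tris(tetrabutylammonium) hydrogen diphosphate, CCCC[N+](CCCC)(CCCC)CCCC.CCCC[N+](CCCC)(CCCC)CCCC.CCCC[N+](CCCC)(CCCC)CCCC.OP(=O)([O-])OP(=O)([O-])[O-]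
Why: SN2 displacement of the allylic bromide by the diphosphate anion, a standard diphosphorylation of allylic halides. No stereocentre is involved and the alkenes are not touched.

Step 3
Reactants: 3 (2E,6E)-farnesyl diphosphate
Product: 4 (+)-(R)-germacrene A
Conditions: recombinant (+)-germacrene A synthase (chicory or lettuce), MgCl2, HEPES pH 7.0, DTT, glycerol, 30 °C, pentane overlay
Reagents that add atoms: none
Why: Divalent magnesium held by the aspartate-rich motifs of the synthase ionizes the diphosphate of 3 to the (2E,6E)-farnesyl cation, and the enzyme keeps the chain coiled so that the distal C10=C11 double bond lies over C1. C10 then bonds to C1 (C6–C7 in the numbering of 26), the charge moves to the tertiary C11, and a base in the pocket, probably the bound diphosphate, removes a proton from a C11 methyl group to leave the isopropenyl group. This is the native reaction of the enzyme and belongs to the ionization-initiated cation–olefin cyclizations of sesquiterpene synthases. The one ring formed is the ten-membered carbocycle, closed by 1,10-attack that is Markovnikov in sense and exo with respect to the distal alkene, since the cationic C11 stays outside the ring. The single new stereocentre (C7 of 26, R) is set by the face of the C10=C11 alkene that the chiral pocket presents to C1, that is, by the catalyst and not by the achiral substrate. The step needs 1,10- over 1,11-closure, retention of both (E)-alkenes, and deprotonation instead of a second cyclization or capture by water. The (E,E) geometry of 3 and the preference for a tertiary cation favour the first; the closed, water-free pocket secures the others. The product is taken into the pentane layer as it forms and kept cold and neutral, because heat would turn it into β-elemene and acid into selinenes.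

Step 4
Reactants: 4 (+)-(R)-germacrene A
Product: 7 germacrene A acid, via germacratrien-12-ol 5 (not isolated), via germacratrien-12-al 6 (not isolated)
Conditions: microsomes with germacrene A oxidase (CYP71AV-subfamily P450, lettuce) and NADPH–P450 reductase, NADP+ (cat.), glucose 6-phosphate, glucose-6-phosphate dehydrogenase, air, phosphate buffer pH 7.5, 30 °C
Reagents that add atoms: dioxygen, O=O
Why: Three successive cytochrome P450 oxidations at the allylic C12 methyl of the isopropenyl group (alcohol, aldehyde, acid) are the native reaction of this oxidase. C7 and the ring alkenes are untouched, and the neutral buffer should prevent cyclization to eudesmane acids.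

Step 5
Reactants: 7 germacrene A acid
Product: 8 8β-hydroxygermacrene A acid
Conditions: microsomes with CYP71BL1 (sunflower germacrene A acid 8β-hydroxylase) and NADPH–P450 reductase, NADP+ (cat.), glucose 6-phosphate, glucose-6-phosphate dehydrogenase, air, phosphate buffer pH 7.5, 30 °C
Reagents that add atoms: dioxygen, O=O
Why: P450 hydroxylation of the unactivated C8–H bond with retention. Position and face (8β) are fixed by the enzyme, whose natural substrate is 7.

Step 6
Reactants: 8 8β-hydroxygermacrene A acid
Product: 10 eupatolide, via 6α,8β-dihydroxy acid 9 (not isolated)
Conditions: microsomes with CYP71DD6 (sunflower eupatolide synthase) and NADPH–P450 reductase, NADP+ (cat.), glucose 6-phosphate, glucose-6-phosphate dehydrogenase, air, phosphate buffer pH 7.5, 30 °C; extraction at pH 5–6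
Reagents that add atoms: dioxygen, O=O
Why: Enzymatic allylic hydroxylation at C6 on the α face, followed by spontaneous lactonization of the γ-hydroxy acid to the trans-fused 6α,12-olide. The new C6 stereocentre is set by the enzyme, and the 8β-hydroxyl does not lactonize under these conditions.

Step 7
Reactants: 10 eupatolide; 11 angelic acid
Product: 13 eupatolide 8-O-angelate, via angelic trichlorobenzoic anhydride 12 (not isolated)
Conditions: 11, 2,4,6-trichlorobenzoyl chloride, Et3N, toluene, rt; then 10, 75 °C
Reagents that add atoms: none
Why: Yamaguchi-type acylation through the mixed anhydride without a nucleophilic catalyst, the conditions under which angelates form without isomerization to tiglates. The C8–O bond is not broken, so C8 keeps its configuration, and 75 °C is well below the temperature of Cope rearrangement of germacrolides.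

Step 8
Reactants: 13 eupatolide 8-O-angelate
Product: 14 1β,10α-epoxide of 13
Conditions: mCPBA (1.0 equiv), NaHCO3, CH2Cl2, 0 °C
Reagents that add atoms: 3-chloroperbenzoic acid, O=C(OO)c1cccc(Cl)c1
Why: Prilezhaev epoxidation of the most electron-rich alkene; the 4,5-alkene is deactivated by the allylic lactone oxygen and the two enoates are electron-poor. Syn addition to the exposed face of the (E)-alkene should give the 1β,10α-epoxide, and the buffer prevents acid-induced cyclization to eudesmanolides.

Step 9
Reactants: 14 1β,10α-epoxide of 13
Product: 16 5β-hydroxy-4(15)-ene, via 5β-hydroperoxide 15 (not isolated)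
Conditions: O2, 5,10,15,20-tetraphenylporphyrin (cat.), visible light, CH2Cl2, 0 °C; then PPh3, 0 °C
Reagents that add atoms: dioxygen, O=O
Why: Schenck ene reaction, a known reaction type for the 4,5-alkene of 1,10-epoxygermacranolides. Singlet oxygen bonds to C5 and takes a hydrogen from C15 on the more crowded side of the alkene, which moves the double bond to C4=C15. Attack from outside the ring should give the 5β (5S) hydroperoxide, which the phosphine reduces without touching C5.

Step 10
Reactants: 16 5β-hydroxy-4(15)-ene
Product: 17 5α-formate
Conditions: HCO2H, PPh3, DIAD, THF, 0 °C to rt (acid added last)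
Reagents that add atoms: formic acid, O=CO
Why: Mitsunobu reaction: formate displaces the allylic alkoxyphosphonium group at C5 by SN2, with clean inversion to the 5α (5R) ester. Adding the acid last keeps the medium buffered, so the epoxide should survive.

Step 11
Reactants: 17 5α-formate
Product: 18 5α-hydroxy-1β,10α-epoxide
Conditions: KHCO3, MeOH–H2O, 0 °C
Reagents that add atoms: none
Why: Formate esters undergo methanolysis far faster than the angelate or the lactone, and bicarbonate is too weak a base to add methanol to the methylene lactone. The C5–O bond is not broken, so the configuration is kept.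

Step 12
Reactants: 18 5α-hydroxy-1β,10α-epoxide
Product: 19 trans-bridged 5α,10β-ether 1β-ol
Conditions: (1S)-(+)-10-camphorsulfonic acid (0.1 equiv), CH2Cl2, 0 °C
Reagents that add atoms: none
Why: Acid-catalysed transannular opening of the epoxide by the 5α-hydroxyl (intramolecular epoxide–alcohol etherification). The oxygen attacks the tertiary C10 from inside the ring, anti to the epoxide oxygen, along the path that C5 takes when 1,10-epoxygermacranolides close to eudesmanolides. Inversion at C10 (oxygen β, methyl α) with retention at C5 is what makes the bridge trans, and it is fixed by the SN2-type mechanism, not by the relative stability of bridged isomers. Ring B closes 7-exo and ring A 7-endo with respect to the epoxide, whose oxygen stays on C1 as the 1β-hydroxyl.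

Step 13
Reactants: 19 trans-bridged 5α,10β-ether 1β-ol
Product: 21 1β,15-diol, via B-alkyl-9-BBN adduct 20 (not isolated)
Conditions: 9-BBN (3 equiv), THF, 0 °C to rt; then NaBO3·4H2O, H2O, rt
Reagents that add atoms: sodium perborate tetrahydrate, [Na+].[Na+].O[B-]1(O)OO[B-](O)(O)OO1
Why: Hydroboration–oxidation of the electron-rich 1,1-disubstituted alkene; boron goes to the terminal C15. Hydrogen is delivered to C4 from the face opposite to C6 and ring B, which should leave H-4 α and the hydroxymethyl group β. The electron-poor methylene lactone and angelate react much more slowly with the electrophilic dialkylborane, and perborate oxidizes the C–B bond with retention under mild conditions.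

Step 14
Reactants: 21 1β,15-diol
Product: 22 15-O-TBS ether
Conditions: TBSCl, imidazole, DMF, 0 °C
Reagents that add atoms: tert-butyldimethylsilyl chloride, CC(C)(C)[Si](C)(C)Cl
Why: Silylation should be selective for the primary hydroxyl over the secondary 1β-hydroxyl, which sits next to the quaternary C10.

Step 15
Reactants: 22 15-O-TBS ether
Product: 23 1-ketone
Conditions: Dess–Martin periodinane, NaHCO3, CH2Cl2, rt
Reagents that add atoms: none
Why: Dess–Martin oxidation of the secondary alcohol under neutral conditions. C10 is quaternary, so no stereocentre next to the new carbonyl can epimerize.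

Step 16
Reactants: 23 1-ketone
Product: 25 2,3-enone silyl ether, via trimethylsilyl enol ether 24 (not isolated)
Conditions: TMSOTf, Et3N, CH2Cl2, 0 °C; then Pd(OAc)2 (1.1 equiv), MeCN, rt
Reagents that add atoms: none
Why: Saegusa–Ito dehydrogenation: soft enolization can only occur towards C2, and the divalent palladium enolate loses a β-hydrogen from C3 to give the cis C2=C3 alkene within the seven-membered ring. The conditions are mild and non-basic, so the γ-hydrogen at C4 should not be removed and the C5 ether oxygen should not be ejected.

Step 17
Reactants: 25 2,3-enone silyl ether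
Product: 26 CNP0274187.1
Conditions: HF·pyridine, pyridine, THF, 0 °C
Reagents that add atoms: none
Why: Buffered acidic fluoride cleaves the primary silyl ether. Basic fluoride is avoided because it could open the bridge by E1cB elimination or isomerize the angelate.

## Compound list

1 | (2E,6E)-farnesol | CC(C)=CCC/C(C)=C/CC/C(C)=C/CO | starting material
2 | (2E,6E)-farnesyl bromide | CC(C)=CCC/C(C)=C/CC/C(C)=C/CBr | intermediate
3 | (2E,6E)-farnesyl diphosphate (drawn as the free acid, handled as the tris-ammonium salt) | CC(C)=CCC/C(C)=C/CC/C(C)=C/COP(=O)(O)OP(=O)(O)O | intermediate
4 | (+)-(R)-germacrene A, (7R)-germacra-1(10)E,4E,11-triene | CC(=C)[C@@H]1CC/C(C)=C/CC/C(C)=C/C1 | intermediate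
5 | (7R)-germacra-1(10)E,4E,11(13)-trien-12-ol | C=C(CO)[C@@H]1CC/C(C)=C/CC/C(C)=C/C1 | intermediate
6 | (7R)-germacra-1(10)E,4E,11(13)-trien-12-al | C=C(C=O)[C@@H]1CC/C(C)=C/CC/C(C)=C/C1 | intermediate
7 | germacrene A acid, germacra-1(10)E,4E,11(13)-trien-12-oic acid | C=C(C(=O)O)[C@@H]1CC/C(C)=C/CC/C(C)=C/C1 | intermediate
8 | 8β-hydroxygermacrene A acid | C=C(C(=O)O)[C@@H]1[C@H](O)C/C(C)=C/CC/C(C)=C/C1 | intermediate
9 | 6α,8β-dihydroxygermacrene A acid | C=C(C(=O)O)[C@@H]1[C@H](O)C/C(C)=C/CC/C(C)=C/[C@H]1O | intermediate
10 | eupatolide, 8β-hydroxygermacra-1(10)E,4E,11(13)-trien-6α,12-olide | C/C1=C\CC/C(C)=C/[C@H]2OC(=O)C(=C)[C@@H]2[C@H](O)C1 | intermediate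
11 | angelic acid, (Z)-2-methylbut-2-enoic acid | C/C=C(/C)C(=O)O | starting material
12 | angelic 2,4,6-trichlorobenzoic anhydride | C/C=C(/C)C(=O)OC(=O)c1c(Cl)cc(Cl)cc1Cl | intermediate
13 | eupatolide 8-O-angelate, 8β-angeloyloxygermacra-1(10)E,4E,11(13)-trien-6α,12-olide | C/C1=C\CC/C(C)=C/[C@H]2OC(=O)C(=C)[C@@H]2[C@H](OC(=O)/C(C)=C\C)C1 | intermediate
14 | 8β-angeloyloxy-1β,10α-epoxygermacra-4E,11(13)-dien-6α,12-olide | C[C@@]12O[C@@H]2CC/C(C)=C/[C@H]3OC(=O)C(=C)[C@@H]3[C@H](OC(=O)/C(C)=C\C)C1 | intermediate
15 | 8β-angeloyloxy-1β,10α-epoxy-5β-hydroperoxygermacra-4(15),11(13)-dien-6α,12-olide | C[C@@]12O[C@@H]2CCC(=C)[C@H](OO)[C@H]3OC(=O)C(=C)[C@@H]3[C@H](OC(=O)/C(C)=C\C)C1 | intermediate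
16 | 8β-angeloyloxy-1β,10α-epoxy-5β-hydroxygermacra-4(15),11(13)-dien-6α,12-olide (5S) | C[C@@]12O[C@@H]2CCC(=C)[C@H](O)[C@H]3OC(=O)C(=C)[C@@H]3[C@H](OC(=O)/C(C)=C\C)C1 | intermediate
17 | 8β-angeloyloxy-1β,10α-epoxy-5α-formyloxygermacra-4(15),11(13)-dien-6α,12-olide | C[C@@]12O[C@@H]2CCC(=C)[C@@H](OC=O)[C@H]3OC(=O)C(=C)[C@@H]3[C@H](OC(=O)/C(C)=C\C)C1 | intermediate
18 | 8β-angeloyloxy-1β,10α-epoxy-5α-hydroxygermacra-4(15),11(13)-dien-6α,12-olide (5R) | C[C@@]12O[C@@H]2CCC(=C)[C@@H](O)[C@H]3OC(=O)C(=C)[C@@H]3[C@H](OC(=O)/C(C)=C\C)C1 | intermediate
19 | 8β-angeloyloxy-5α,10β-epoxy-1β-hydroxygermacra-4(15),11(13)-dien-6α,12-olide (trans bridge, 14-methyl α) | C=C1C(=O)O[C@@H]2[C@@H]3O[C@@](C)(C[C@@H](OC(=O)/C(C)=C\C)[C@@H]12)[C@H](O)CCC3=C | intermediate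
20 | 15-(9-borabicyclo[3.3.1]nonan-9-yl) adduct of 19 (4αH) | C=C1C(=O)O[C@@H]2[C@@H]3O[C@@](C)(C[C@@H](OC(=O)/C(C)=C\C)[C@@H]12)[C@H](O)CC[C@@H]3CB4C5CCCC4CCC5 | intermediate
21 | 8β-angeloyloxy-5α,10β-epoxy-1β,15-dihydroxy-4αH-germacr-11(13)-en-6α,12-olide | C=C1C(=O)O[C@@H]2[C@@H]3O[C@@](C)(C[C@@H](OC(=O)/C(C)=C\C)[C@@H]12)[C@H](O)CC[C@@H]3CO | intermediate
22 | 15-O-tert-butyldimethylsilyl ether of 21 | C=C1C(=O)O[C@@H]2[C@@H]3O[C@@](C)(C[C@@H](OC(=O)/C(C)=C\C)[C@@H]12)[C@H](O)CC[C@@H]3CO[Si](C)(C)C(C)(C)C | intermediate
23 | 8β-angeloyloxy-15-(tert-butyldimethylsilyloxy)-5α,10β-epoxy-1-oxo-4αH-germacr-11(13)-en-6α,12-olide | C=C1C(=O)O[C@@H]2[C@@H]3O[C@@](C)(C[C@@H](OC(=O)/C(C)=C\C)[C@@H]12)C(=O)CC[C@@H]3CO[Si](C)(C)C(C)(C)C | intermediate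
24 | 1-trimethylsilyloxy-1-ene (enol silane) of 23 | C=C1C(=O)O[C@@H]2[C@@H]3O[C@@](C)(C[C@@H](OC(=O)/C(C)=C\C)[C@@H]12)C(O[Si](C)(C)C)=CC[C@@H]3CO[Si](C)(C)C(C)(C)C | intermediate
25 | 15-O-tert-butyldimethylsilyl ether of 26 | C=C1C(=O)O[C@@H]2[C@@H]3O[C@@](C)(C[C@@H](OC(=O)/C(C)=C\C)[C@@H]12)C(=O)C=C[C@@H]3CO[Si](C)(C)C(C)(C)C | intermediate
26 | CNP0274187.1, 8β-angeloyloxy-5α,10β-epoxy-15-hydroxy-1-oxo-4αH-germacra-2,11(13)-dien-6α,12-olide | C=C1C(=O)O[C@@H]2[C@@H]3O[C@@](C)(C[C@@H](OC(=O)/C(C)=C\C)[C@@H]12)C(=O)C=C[C@@H]3CO | target

## Step count and least certain steps

Total step count: 17. Longest linear sequence: 17 steps, from 1 to 26; 11 enters at step 7.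

**Step 3 (key step).** The cyclization itself is the native reaction. What is most likely to go wrong is loss of the product after it forms: Cope rearrangement on warming, proton-induced transannular cyclization on acidic surfaces, and evaporation, on top of slow turnover through product inhibition. The fallback is not to isolate the hydrocarbon. Starting from 3, the synthase and the oxidase microsomes of step 4, with the NADPH-regenerating system, are run in one pot so that 4 is oxidized as it is released. The path returns to the route at the more robust acid 7. It makes no compound outside the list (F0). The same coupling can be moved into a yeast strain that carries both enzymes.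

**Step 12.** Three things may go wrong. The hydroxyl may attack C1 instead of C10, closing a six-membered 1,5-ether. The C4=C15 alkene may take part in the opening. Or the closure to the strained trans bridge may be slow enough for elimination or hydride shift of the activated epoxide to take over. The fallback reverses the roles of the two carbons and starts from 16, which already has the 5β-oxygen needed for a leaving group:
- methanesulfonyl chloride and Et3N would give the 5β-mesylate F1;
- dilute aqueous HClO4 in THF would open the epoxide at C10 with inversion to the 1β,10β-diol mesylate F2;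
- 4-methoxybenzyl trichloroacetimidate with catalytic acid would cap the secondary 1β-hydroxyl to give the 1-O-(4-methoxybenzyl) ether F3;
- NaH in THF would then let the tertiary 10β-alkoxide displace the mesylate at C5 with inversion to give the bridged 1-O-(4-methoxybenzyl) ether F4;
- DDQ in wet CH2Cl2 would remove the benzyl ether, and the path comes back at 19.

**Step 10.** The displacement at C5 is hindered by the oxygen-bearing C6. Attack at C15 with allylic transposition, elimination to a diene, or acid-triggered opening of the epoxide may compete with the SN2 inversion. The fallback is an oxidation–reduction sequence from 16. Dess–Martin oxidation would give the 4(15)-en-5-one F5. Corey–Bakshi–Shibata reduction with the (R)-oxazaborolidine and catecholborane at −78 °C should deliver the 5α-alcohol if the alkenyl arm acts as the large group; the other catalyst enantiomer is used if it does not. The path returns at 18 and also removes step 11.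

**Step 13.** The dialkylborane may reduce or hydroborate the methylene lactone in competition with the C4=C15 alkene, and the face of addition at C4 rests on a steric argument only. The fallback masks the lactone, starting from 19. Benzeneselenol, from (PhSe)2 and NaBH4 in ethanol and then acetic acid, would add to C13 to give the 13-phenylseleno-11βH,13-dihydro adduct F6; the C11 configuration is of no consequence. 9-BBN would then give the borane F7. NaBO3·4H2O would oxidize both boron and selenium, and the selenoxide F8 should eliminate at room temperature to restore the methylene group. The path returns at 21.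

**Step 16.** Silylation may be slow at the hindered ketone. Once the enone forms, any base present may remove the C4 hydrogen and open the bridge, and palladium hydride may isomerize the angelate. The fallback, from 23, is direct dehydrogenation with 2-iodoxybenzoic acid in DMSO at 70 °C. It needs no enol silane and no metal, and it returns at 25. It makes no compound outside the list (F0).

## Further compounds

F0 | step 3 | none | none
F1 | step 12 | 5β-methanesulfonate of 16 | C[C@@]12O[C@@H]2CCC(=C)[C@H](OS(C)(=O)=O)[C@H]3OC(=O)C(=C)[C@@H]3[C@H](OC(=O)/C(C)=C\C)C1
F2 | step 12 | 8β-angeloyloxy-1β,10β-dihydroxy-5β-mesyloxygermacra-4(15),11(13)-dien-6α,12-olide (14-methyl α) | C[C@@]1(O)[C@H](O)CCC(=C)[C@H](OS(C)(=O)=O)[C@H]2OC(=O)C(=C)[C@@H]2[C@H](OC(=O)/C(C)=C\C)C1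
F3 | step 12 | 1-O-(4-methoxybenzyl) ether of F2 | C[C@@]1(O)[C@H](OCc2ccc(OC)cc2)CCC(=C)[C@H](OS(C)(=O)=O)[C@H]2OC(=O)C(=C)[C@@H]2[C@H](OC(=O)/C(C)=C\C)C1
F4 | step 12 | 1-O-(4-methoxybenzyl) ether of 19 | C=C1C(=O)O[C@@H]2[C@@H]3O[C@@](C)(C[C@@H](OC(=O)/C(C)=C\C)[C@@H]12)[C@H](OCc4ccc(OC)cc4)CCC3=C
F5 | step 10 | 8β-angeloyloxy-1β,10α-epoxy-5-oxogermacra-4(15),11(13)-dien-6α,12-olide | C[C@@]12O[C@@H]2CCC(=C)C(=O)[C@H]3OC(=O)C(=C)[C@@H]3[C@H](OC(=O)/C(C)=C\C)C1
F6 | step 13 | 13-phenylseleno-11βH,13-dihydro adduct of 19 | c1ccccc1[Se]C[C@@H]1C(=O)O[C@@H]2[C@@H]3O[C@@](C)(C[C@@H](OC(=O)/C(C)=C\C)[C@@H]12)[C@H](O)CCC3=C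
F7 | step 13 | 15-(9-borabicyclo[3.3.1]nonan-9-yl) adduct of F6 | c1ccccc1[Se]C[C@@H]1C(=O)O[C@@H]2[C@@H]3O[C@@](C)(C[C@@H](OC(=O)/C(C)=C\C)[C@@H]12)[C@H](O)CC[C@@H]3CB4C5CCCC4CCC5
F8 | step 13 | 13-phenylseleninyl-11βH,13-dihydro derivative of 21 (selenoxide) | c1ccccc1[Se](=O)C[C@@H]1C(=O)O[C@@H]2[C@@H]3O[C@@](C)(C[C@@H](OC(=O)/C(C)=C\C)[C@@H]12)[C@H](O)CC[C@@H]3CO
F0 | step 16 | none | none
A1 | alternative 1 | tricyclic C8 tert-butyldimethylsilyl enol ether with 15-O-silyl ether | C=C1C(=O)O[C@@H]2[C@@H]3O[C@@](C)(C=C(O[Si](C)(C)C(C)(C)C)[C@@H]12)C(=O)C=C[C@@H]3CO[Si](C)(C)C(C)(C)C
A2 | alternative 2 | (E)-cyclodec-5-enone with C10 methoxymethyl ether, C8 and C15 silyl ethers and C7 isopropenyl group | O=C1CC[C@H](CO[Si](C)(C)C(C)(C)C)/C=C/[C@H](C(C)=C)[C@H](O[Si](C)(C)C(C)(C)C)C[C@]1(C)OCOC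
A3 | alternative 3 | ring B oxepane with C8 carbinol, C7 methyl acrylate unit, C6 4-methoxybenzyl ether and two vinyl side chains | C=C(C(=O)OC)[C@@H]1[C@H](O)C[C@@](C)([C@H](O[Si](CC)(CC)CC)C=C)O[C@H]([C@@H](CO[Si](C)(C)C(C)(C)C)C=C)[C@H]1OCc2ccc(OC)cc2
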